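**Plan**

1. The target is 2-acetoxy-3,6-bis(4-hydroxyphenyl)-1,4-benzoquinone, ring numbered C1(=O), C2(OAc), C3(Ar), C4(=O), C5(H), C6(Ar). Remark: it has no stereocentre, so it is one achiral compound and no asymmetric step is needed.
2. Enabling feature: C2(O)–C3(Ar)–C4(O)–C5 of the six-membered ring is a 2-aryl-1,3-dioxygenated butadiene, and C6(Ar)–C1 is a β-nitrostyrene whose nitro carbon is C1 at a masked carbonyl level.
3. Retrosynthesis: remove the benzyl and acetyl groups, take the quinone back to a catechol and its 1,2-dione tautomer, return the C1 carbonyl to a nitro group, then cut C5–C6 and C1–C2 in a [4+2] sense.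
4. Forward: an arylacetate is C-acetylated, O-methylated and silylated to the ketene acetal diene; a Henry condensation gives the nitrostyrene; their cycloaddition closes the only new ring.
5. After ring formation: oxidative Nef reaction and enolisation to the catechol, oxidation with hydrolysis of the methyl ether to the hydroxyquinone, acetylation, debenzylation.
6. Stereochemistry: the two centres made in the cycloaddition (trans, racemic) are erased on aromatisation; nothing stereochemical is carried to the target.

Key step: step 5

Compounds 1, 8 and 9 are taken as commercially available.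

**Step 1**
Reactants: 1 methyl 4-(benzyloxy)phenylacetate
Product: 4 methyl 2-[4-(benzyloxy)phenyl]-3-oxobutanoate, via lithium ester enolate 2 (not isolated), via lithium enolate of the keto ester 3 (not isolated)
Conditions: LiHMDS (2.1 equiv), THF, −78 °C; AcCl (1.1 equiv), −78 → 0 °C; 1 M HCl quench
Reagents that add atoms: acetyl chloride, CC(=O)Cl
Why: Claisen-type C-acylation of a lithium ester enolate by an acid chloride should give the β-keto ester, the second equivalent of base holding the more acidic product as its enolate until the quench; the benzylic carbon is configurationally labile and of no consequence.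

**Step 2**
Reactants: 4 methyl 2-[4-(benzyloxy)phenyl]-3-oxobutanoate
Product: 5 methyl (2E)-2-[4-(benzyloxy)phenyl]-3-methoxybut-2-enoate (E drawn; an E/Z mixture is acceptable)
Conditions: HC(OMe)3 (3 equiv), cat. H2SO4, MeOH, rt → 60 °C
Reagents that add atoms: trimethyl orthoformate, COC(OC)OC
Why: Acid-catalysed ketalisation with the orthoformate and loss of methanol (enol ether formation, as used for β-methoxy crotonates) should give the β-methoxy enoate; geometric or double-bond isomers are tolerable because all give the same dienolate in step 3.

**Step 3**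
Reactants: 5 methyl (2E)-2-[4-(benzyloxy)phenyl]-3-methoxybut-2-enoate
Product: 7 (1Z)-2-[4-(benzyloxy)phenyl]-1,3-dimethoxy-1-(trimethylsilyloxy)buta-1,3-diene (ketene acetal geometry drawn Z; either isomer serves), via lithium dienolate 6 (not isolated)
Conditions: LDA (1.15 equiv), THF, −78 °C; TMSCl (1.3 equiv), −78 °C → rt; pentane, filtration, used crude
Reagents that add atoms: chlorotrimethylsilane, C[Si](C)(C)Cl
Why: γ-Deprotonation of a β-methoxy enoate and O-silylation of the dienolate is the standard silyl ketene acetal formation leading to Brassard-type dienes; the α-carbon is fully substituted, so only the methyl group can be deprotonated.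

**Step 4**
Reactants: 8 4-(benzyloxy)benzaldehyde; 9 nitromethane
Product: 10 (E)-1-(benzyloxy)-4-(2-nitrovinyl)benzene
Conditions: NH4OAc, AcOH, 100 °C
Reagents that add atoms: none
Why: Henry condensation (nitroaldol addition then dehydration) should give the thermodynamically favoured E-nitroalkene, and the benzyl ether is stable to hot acetic acid.

**Step 5**
Reactants: 7 (1Z)-2-[4-(benzyloxy)phenyl]-1,3-dimethoxy-1-(trimethylsilyloxy)buta-1,3-diene; 10 (E)-1-(benzyloxy)-4-(2-nitrovinyl)benzene
Product: 12 trans-2,5-bis[4-(benzyloxy)phenyl]-3-methoxy-6-nitrocyclohex-2-en-1-one (racemic), via silyl methyl ketal cycloadduct 11 (not isolated)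
Conditions: 7 (1.4 equiv), toluene, rt → 60 °C; then 1 M HCl–THF, 0 °C
Reagents that add atoms: none
Why: The electron-rich 1,1,3-trioxygenated diene and the electron-poor nitroalkene should combine in a normal-demand, strongly asynchronous [4+2] cycloaddition (at the limit a Mukaiyama–Michael addition followed by collapse of the nitronate carbon onto the oxocarbenium carbon), the closest known reaction type being the Diels–Alder reaction of Danishefsky- and Brassard-type silyloxydienes with β-nitrostyrenes. The single ring is closed in this [4+2] mode (6-exo-trig if the second bond forms stepwise), creating C5–C6 and C1–C2 in quinone numbering. Regiochemistry is the one selectivity the step needs and follows from matched polarisation: the unsubstituted CH2 terminus carries the largest HOMO coefficient of the vinylogous ketene acetal and bonds to the aryl-bearing β-carbon of the nitroalkene, which leaves the ketene acetal carbon to bond to the nitro carbon. The two new stereocentres (aryl-bearing and nitro-bearing carbons) should be trans because the E geometry of 10 is transferred suprafacially and the acidic nitro-bearing carbon can epimerise to the diequatorial isomer; with no chiral element the product is racemic, and both centres are removed later. The ketal carbon of 11 forms as an uncontrolled mixture that does not matter, because cold dilute acid collapses the silyl methyl ketal to the ketone. The vinylogous ester is far less acid-labile than the mixed ketal and should survive, so the ring then holds oxygen at C2 and C4 and the nitro group at C1.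

**Step 6**
Reactants: 12 trans-2,5-bis[4-(benzyloxy)phenyl]-3-methoxy-6-nitrocyclohex-2-en-1-one
Product: 15 3,6-bis[4-(benzyloxy)phenyl]-4-methoxybenzene-1,2-diol, via potassium nitronate 13 (not isolated), via cyclohexene-1,2-dione 14 (not isolated)
Conditions: KOtBu (1.0 equiv), THF, 0 °C; DMDO (1.05 equiv, freshly prepared in acetone), −40 → 0 °C; pH 7 buffer, under argon
Reagents that add atoms: dimethyldioxirane, CC1(C)OO1
Why: In this oxidative Nef reaction the nitronate is C-hydroxylated by the dioxirane and expels nitrite to give the 1,2-dione, which is the keto tautomer of an aromatic catechol and should enolise irreversibly, erasing the last stereocentre; the anionic nitronate should outcompete the neutral vinylogous ester alkene and the neutral catechol for the single equivalent of oxidant.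

**Step 7**
Reactants: 15 3,6-bis[4-(benzyloxy)phenyl]-4-methoxybenzene-1,2-diol
Product: 17 3,6-bis[4-(benzyloxy)phenyl]-2-hydroxy-1,4-benzoquinone, via 4-methoxy-1,2-benzoquinone 16 (not isolated)
Conditions: PhI(OAc)2 (1.05 equiv), MeCN–H2O (4:1), 0 °C; then 1 M HCl, rt
Reagents that add atoms: water, O
Why: Two-electron oxidation of the catechol by the iodine(III) reagent gives the ortho-quinone, whose vinylogous methyl ester should hydrolyse under acid by addition–elimination of water at C4 to the 2-hydroxy-1,4-benzoquinone, the stable tautomer; the benzyl ethers are inert to both reagents.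

**Step 8**
Reactants: 17 3,6-bis[4-(benzyloxy)phenyl]-2-hydroxy-1,4-benzoquinone
Product: 18 2,5-bis[4-(benzyloxy)phenyl]-3,6-dioxocyclohexa-1,4-dien-1-yl acetate
Conditions: Ac2O (1.5 equiv), pyridine (2 equiv), CH2Cl2, 0 °C, short reaction time
Reagents that add atoms: acetic anhydride, CC(=O)OC(C)=O
Why: O-Acetylation of the acidic enolic hydroxyl of a hydroxyquinone with acetic anhydride and pyridine is routine, and with both phenols still benzylated it is the only free hydroxyl.

**Step 9**
Reactants: 18 2,5-bis[4-(benzyloxy)phenyl]-3,6-dioxocyclohexa-1,4-dien-1-yl acetate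
Product: 20 neonambiquinone A [2,5-bis(4-hydroxyphenyl)-3,6-dioxocyclohexa-1,4-dien-1-yl acetate], via acetoxyhydroquinone 19 (not isolated)
Conditions: H2 (1 atm), 10% Pd/C, EtOAc, rt; filtration under argon; DDQ (1.0 equiv), 0 °C
Reagents that add atoms: none
Why: Catalytic hydrogenolysis should cleave both benzyl ethers while reducing the quinone to the hydroquinone, and DDQ then dehydrogenates the hydroquinone back to the quinone; the medium stays neutral and non-nucleophilic throughout, which should keep the labile acetate on O2.

**Compound list**

1 | methyl 4-(benzyloxy)phenylacetate | COC(=O)Cc1ccc(OCc2ccccc2)cc1 | starting material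
2 | lithium enolate of 1 (not isolated; geometry undefined) | COC(O[Li])=Cc1ccc(OCc2ccccc2)cc1 | intermediate
3 | lithium enolate of keto ester 4 (not isolated) | COC(=O)C(c1ccc(OCc2ccccc2)cc1)=C(C)O[Li] | intermediate
4 | methyl 2-[4-(benzyloxy)phenyl]-3-oxobutanoate (racemic, enolisable centre) | COC(=O)C(C(C)=O)c1ccc(OCc2ccccc2)cc1 | intermediate
5 | methyl (2E)-2-[4-(benzyloxy)phenyl]-3-methoxybut-2-enoate | COC(=O)/C(c1ccc(OCc2ccccc2)cc1)=C(/OC)C | intermediate
6 | lithium dienolate of 5 (not isolated) | C=C(OC)C(c1ccc(OCc2ccccc2)cc1)=C(OC)O[Li] | intermediate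
7 | (1Z)-2-[4-(benzyloxy)phenyl]-1,3-dimethoxy-1-(trimethylsilyloxy)buta-1,3-diene | C=C(OC)/C(c1ccc(OCc2ccccc2)cc1)=C(/OC)O[Si](C)(C)C | intermediate
8 | 4-(benzyloxy)benzaldehyde | O=Cc1ccc(OCc2ccccc2)cc1 | starting material
9 | nitromethane | C[N+](=O)[O-] | starting material
10 | (E)-1-(benzyloxy)-4-(2-nitrovinyl)benzene | O=[N+]([O-])/C=C/c1ccc(OCc2ccccc2)cc1 | intermediate
11 | trans-2,5-bis[4-(benzyloxy)phenyl]-1,3-dimethoxy-6-nitro-1-(trimethylsilyloxy)cyclohex-2-ene (not isolated; racemic, ketal carbon a mixture) | COC1=C(c2ccc(OCc3ccccc3)cc2)C(OC)(O[Si](C)(C)C)[C@H]([N+](=O)[O-])[C@@H](c2ccc(OCc3ccccc3)cc2)C1 | intermediate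
12 | trans-2,5-bis[4-(benzyloxy)phenyl]-3-methoxy-6-nitrocyclohex-2-en-1-one (racemic, 5R*,6R*; one enantiomer drawn) | COC1=C(c2ccc(OCc3ccccc3)cc2)C(=O)[C@H]([N+](=O)[O-])[C@@H](c2ccc(OCc3ccccc3)cc2)C1 | intermediate
13 | potassium nitronate of 12 (not isolated; racemic) | COC1=C(c2ccc(OCc3ccccc3)cc2)C(=O)C(=[N+]([O-])[O-])[C@@H](c2ccc(OCc3ccccc3)cc2)C1.[K+] | intermediate
14 | 3,6-bis[4-(benzyloxy)phenyl]-4-methoxycyclohex-3-ene-1,2-dione (not isolated; racemic) | COC1=C(c2ccc(OCc3ccccc3)cc2)C(=O)C(=O)[C@@H](c2ccc(OCc3ccccc3)cc2)C1 | intermediate
15 | 3,6-bis[4-(benzyloxy)phenyl]-4-methoxybenzene-1,2-diol | COc1cc(-c2ccc(OCc3ccccc3)cc2)c(O)c(O)c1-c1ccc(OCc2ccccc2)cc1 | intermediate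
16 | 3,6-bis[4-(benzyloxy)phenyl]-4-methoxy-1,2-benzoquinone (not isolated) | COC1=C(c2ccc(OCc3ccccc3)cc2)C(=O)C(=O)C(c2ccc(OCc3ccccc3)cc2)=C1 | intermediate
17 | 3,6-bis[4-(benzyloxy)phenyl]-2-hydroxy-1,4-benzoquinone | OC1=C(c2ccc(OCc3ccccc3)cc2)C(=O)C=C(c2ccc(OCc3ccccc3)cc2)C1=O | intermediate
18 | 2,5-bis[4-(benzyloxy)phenyl]-3,6-dioxocyclohexa-1,4-dien-1-yl acetate | CC(=O)OC1=C(c2ccc(OCc3ccccc3)cc2)C(=O)C=C(c2ccc(OCc3ccccc3)cc2)C1=O | intermediate
19 | 3,6-dihydroxy-2,5-bis(4-hydroxyphenyl)phenyl acetate (not isolated) | CC(=O)Oc1c(O)c(-c2ccc(O)cc2)cc(O)c1-c1ccc(O)cc1 | intermediate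
20 | neonambiquinone A, 2,5-bis(4-hydroxyphenyl)-3,6-dioxocyclohexa-1,4-dien-1-yl acetate (achiral) | CC(=O)OC1=C(c2ccc(O)cc2)C(=O)C=C(c2ccc(O)cc2)C1=O | target

**Totals**

Total step count: 9. Longest linear sequence: 8 steps (steps 1, 2, 3, 5, 6, 7, 8, 9 from compound 1).

**Steps most likely to fail**

Step 5. The addition may stop after the first C–C bond, with silyl transfer to the nitronate leaving an open chain. The hindered, moisture-sensitive diene may also be lost by protodesilylation before it reacts. The fallback sets out from enol ether 5 and nitrostyrene 10 and builds the same two bonds anionically. Lithium dienolate 6 (LDA, THF, −78 °C) should add through its γ-carbon to 10 in a vinylogous Michael addition, and protonation should give methyl 2,5-bis[4-(benzyloxy)phenyl]-3-methoxy-6-nitrohex-2-enoate F1. Treatment with KOtBu (2.2 equiv) in THF should then close the ring by a Dieckmann-type Claisen acylation of the nitronate carbon by the methyl ester. The enol ether geometry can equilibrate through the dienolate, and deprotonation of the acidic α-nitro ketone drives the closure. Acidification returns the route at compound 12.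

Step 6. The catechol may be over-oxidised as it forms, or the α-nitro ketone may suffer retro-Claisen ring opening before the oxygen transfer. The fallback sets out from compound 12 and unmasks the carbonyl reductively. Buffered aqueous TiCl3 (NH4OAc, THF–H2O, rt) should reduce the nitro group to the imine level, at which the ring tautomerises to the aromatic 2-amino-3,6-bis[4-(benzyloxy)phenyl]-5-methoxyphenol F2. Oxidation of this para-methoxy aniline with PhI(OAc)2 in aqueous MeCN gives the quinone imine, and 1 M HCl should hydrolyse it with loss of ammonia and methanol. This returns the route at compound 17 and skips compounds 15 and 16.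

Step 9. The acetyl group may migrate to the neighbouring hydroxyl while the molecule is at the hydroquinone level, or re-oxidation may be incomplete. The fallback sets out from compound 18 and never leaves the quinone oxidation level. BCl3 with pentamethylbenzene as cation scavenger (CH2Cl2, −78 °C, pH 7 buffer quench) should cleave both aryl benzyl ethers by Lewis-acid activation and leave the acetate and the quinone untouched. It arrives directly at compound 20, and no new compound arises (F0).

**Further compounds**

F1 | step 5 | methyl 2,5-bis[4-(benzyloxy)phenyl]-3-methoxy-6-nitrohex-2-enoate (racemic, alkene geometry mixed) | COC(=O)C(c1ccc(OCc2ccccc2)cc1)=C(OC)CC(C[N+](=O)[O-])c1ccc(OCc2ccccc2)cc1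
F2 | step 6 | 2-amino-3,6-bis[4-(benzyloxy)phenyl]-5-methoxyphenol | COc1cc(-c2ccc(OCc3ccccc3)cc2)c(N)c(O)c1-c1ccc(OCc2ccccc2)cc1
F0 | step 9 | none | none
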